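**Retrosynthetic overview**
1. Last step: an intramolecular Nozaki–Hiyama–Kishi addition (C11 alkenyl iodide to C12 aldehyde) closes the 14-membered ring and creates the C12 carbinol.
2. Late fragment union at C4–C5: an 11-carbon alkenyl metal (C12–C14, C1–C4, isopropylidene) adds to a 9-carbon epoxy aldehyde (C5–C11); oxidation then gives the α-isopropylidene epoxy ketone.
3. Alkenyl bromide half: pent-4-yn-1-ol → carboalumination → Sharpless epoxidation → epoxy iodide/Zn transposition (sets C1) → 9-BBN/Suzuki coupling with Me2C=CBr2 (made from acetone).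
4. Epoxy aldehyde half: TMS-propyne + 1-bromobut-2-yne → 1,5-diyne → carboalumination → hydrozirconation/iodination → Sharpless epoxidation (sets C6, C7) → oxidation.
5. Ring order: oxirane first (fragment stage), 14-membered carbocycle last.

**Assumptions:** Atom labels C1–C14 follow the target ring: C1 = C(OAc)Me, C4 = C(=CMe2), C5 = ketone, C6/C7 = oxirane, C10=C11 = alkene, C12 = CHOH. In these labels the target is (1R,6R,7S,10E,12R). The SiMe3 group of 12 is treated as a protecting group. The C12 configuration is not reagent-controlled in step 19 (see the first fallback).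

**Step 1**
Reactants: 1 pent-4-yn-1-ol
Product: 2 tert-butyldimethyl(pent-4-yn-1-yloxy)silane
Conditions: TBSCl, imidazole, DMF, 0 °C → rt
Reagents that add atoms: tert-butyldimethylsilyl chloride, CC(C)(C)[Si](C)(C)Cl
Why: Standard imidazole-promoted silylation of the primary alcohol gives an ether that survives Me3Al, Zn, Pd and t-BuLi and can later be cleaved next to the acetate.

**Step 2**
Reactants: 2 tert-butyldimethyl(pent-4-yn-1-yloxy)silane
Product: 4 (E)-6-((tert-butyldimethylsilyl)oxy)-3-methylhex-2-en-1-ol, via alkenyldimethylalane 3 (not isolated)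
Conditions: Me3Al, Cp2ZrCl2 (cat.), CH2Cl2, 0 °C → rt; then (CH2O)n, THF, 0 °C → rt; aq. Rochelle salt
Reagents that add atoms: trimethylaluminium, C[Al](C)C; formaldehyde (as paraformaldehyde), C=O
Why: Negishi Zr-catalysed methylalumination adds Me and Al syn across the terminal alkyne with Al at the terminus, and hydroxymethylation of the C–Al bond with retention fixes the (E)-trisubstituted allylic alcohol.

**Step 3**
Reactants: 4 (E)-6-((tert-butyldimethylsilyl)oxy)-3-methylhex-2-en-1-ol
Product: 5 ((2S,3S)-3-(3-((tert-butyldimethylsilyl)oxy)propyl)-3-methyloxiran-2-yl)methanol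
Conditions: Ti(OiPr)4 (10 mol%), L-(+)-DET (12 mol%), t-BuOOH, 4 Å MS, CH2Cl2, –20 °C
Reagents that add atoms: tert-butyl hydroperoxide, CC(C)(C)OO
Why: Katsuki–Sharpless asymmetric epoxidation of an (E)-3-methylalk-2-en-1-ol with L-(+)-tartrate gives the (2S,3S)-epoxide (as with geraniol), and its quaternary carbon is the future C1.

**Step 4**
Reactants: 5 ((2S,3S)-3-(3-((tert-butyldimethylsilyl)oxy)propyl)-3-methyloxiran-2-yl)methanol
Product: 6 tert-butyl(3-((2S,3R)-3-(iodomethyl)-2-methyloxiran-2-yl)propoxy)dimethylsilane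
Conditions: I2, PPh3, imidazole, THF/MeCN, 0 °C
Reagents that add atoms: iodine, II
Why: Appel-type iodination converts only the primary hydroxyl and leaves the epoxide stereocentres and the silyl ether untouched.

**Step 5**
Reactants: 6 tert-butyl(3-((2S,3R)-3-(iodomethyl)-2-methyloxiran-2-yl)propoxy)dimethylsilane
Product: 7 (S)-6-((tert-butyldimethylsilyl)oxy)-3-methylhex-1-en-3-ol
Conditions: Zn dust, EtOH, reflux; aq. NH4Cl
Reagents that add atoms: none
Why: Zinc insertion into the C–I bond and β-elimination of the epoxide oxygen (reductive epoxide opening) give the transposed tertiary allylic alcohol, and because the quaternary C–O bond is not broken the (3S)-epoxide carbon becomes the (S)-carbinol.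

**Step 6**
Reactants: 8 acetone
Product: 9 1,1-dibromo-2-methylprop-1-ene
Conditions: CBr4, PPh3 (2 equiv), CH2Cl2, 0 °C; then acetone, 40 °C; distillation
Reagents that add atoms: carbon tetrabromide, BrC(Br)(Br)Br
Why: Ramirez dibromo-olefination with the ylide Ph3P=CBr2 formed in the flask converts the ketone into the symmetrical gem-dibromoalkene, which has no stereochemical issue.

**Step 7**
Reactants: 7 (S)-6-((tert-butyldimethylsilyl)oxy)-3-methylhex-1-en-3-ol; 9 1,1-dibromo-2-methylprop-1-ene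
Product: 11 (S)-7-bromo-1-((tert-butyldimethylsilyl)oxy)-4,8-dimethylnon-7-en-4-ol, via B-alkyl-9-BBN borane 10 (not isolated)
Conditions: 9-BBN (1.5 equiv), THF, 0 °C → rt; then 9 (3 equiv), PdCl2(dppf) (5 mol%), AsPh3, Cs2CO3, DMF/H2O, rt
Reagents that add atoms: none
Why: Anti-Markovnikov hydroboration of the vinyl group and a B-alkyl Suzuki–Miyaura mono-coupling build C3–C4, since the first C–Br bond of the gem-dibromide adds to Pd(0) much faster than the hindered tetrasubstituted bromoalkene product, and no stereocentre is touched.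

**Step 8**
Reactants: 12 trimethyl(prop-1-yn-1-yl)silane; 13 1-bromobut-2-yne
Product: 15 hepta-1,5-diyn-1-yltrimethylsilane, via propargyllithium reagent 14 (not isolated)
Conditions: n-BuLi, TMEDA, THF, –78 → –20 °C; then 13, –78 °C → rt
Reagents that add atoms: none
Why: Lithiated 1-TMS-propyne alkylates at its propargylic carbon (Corey–Kirst propargylation) in an SN2 reaction with the primary propargylic bromide to give the 1,5-diyne.

**Step 9**
Reactants: 15 hepta-1,5-diyn-1-yltrimethylsilane
Product: 16 hepta-1,5-diyne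
Conditions: K2CO3 (cat.), MeOH, rt; pentane extraction (volatile)
Reagents that add atoms: none
Why: Base-catalysed methanolysis of the C(sp)–Si bond frees the terminal alkyne and leaves the internal alkyne unchanged.

**Step 10**
Reactants: 16 hepta-1,5-diyne
Product: 18 (E)-3-methyloct-2-en-6-yn-1-ol, via alkenyldimethylalane 17 (not isolated)
Conditions: Me3Al, Cp2ZrCl2 (cat.), CH2Cl2, 0 °C → rt (stopped when the terminal alkyne is consumed); then (CH2O)n, THF, 0 °C → rt; aq. Rochelle salt
Reagents that add atoms: trimethylaluminium, C[Al](C)C; formaldehyde (as paraformaldehyde), C=O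
Why: Negishi carboalumination is much faster at the terminal than at the internal alkyne, and syn Me–Al addition followed by formaldehyde trapping with retention gives the (E)-allylic alcohol (C6=C7 precursor).

**Step 11**
Reactants: 18 (E)-3-methyloct-2-en-6-yn-1-ol
Product: 20 (2E,6E)-7-iodo-3-methylocta-2,6-dien-1-ol, via bis-zirconocene adduct 19 (not isolated)
Conditions: Cp2Zr(H)Cl (3 equiv), THF, rt → 45 °C; then I2, 0 °C; aq. NaHCO3/Na2S2O3
Reagents that add atoms: iodine, II
Why: Syn hydrozirconation with excess Schwartz reagent equilibrates Zr to the less hindered methyl-bearing alkyne carbon (about 9:1), and iodinolysis with retention gives the (E)-2-iodoalkene that carries the C10=C11 geometry.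

**Step 12**
Reactants: 20 (2E,6E)-7-iodo-3-methylocta-2,6-dien-1-ol
Product: 21 ((2S,3S)-3-((E)-4-iodopent-3-en-1-yl)-3-methyloxiran-2-yl)methanol
Conditions: Ti(OiPr)4 (10 mol%), L-(+)-DET (12 mol%), t-BuOOH, 4 Å MS, CH2Cl2, –20 °C
Reagents that add atoms: tert-butyl hydroperoxide, CC(C)(C)OO
Why: Sharpless asymmetric epoxidation with L-(+)-tartrate epoxidises only the allylic-alcohol alkene and gives the (2S,3S)-epoxide, which is the C6/C7 configuration of the target (6R,7S once C5 is a ketone).

**Step 13**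
Reactants: 21 ((2S,3S)-3-((E)-4-iodopent-3-en-1-yl)-3-methyloxiran-2-yl)methanol
Product: 22 (2R,3S)-3-((E)-4-iodopent-3-en-1-yl)-3-methyloxirane-2-carbaldehyde
Conditions: TEMPO (10 mol%), PhI(OAc)2, CH2Cl2, rt
Reagents that add atoms: none
Why: The TEMPO/PhI(OAc)2 oxidation stops at the aldehyde and does not open or epimerise the epoxide or affect the vinyl iodide.

**Step 14**
Reactants: 11 (S)-7-bromo-1-((tert-butyldimethylsilyl)oxy)-4,8-dimethylnon-7-en-4-ol; 22 (2R,3S)-3-((E)-4-iodopent-3-en-1-yl)-3-methyloxirane-2-carbaldehyde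
Product: 25 (5R)-8-((tert-butyldimethylsilyl)oxy)-1-((2S,3S)-3-((E)-4-iodopent-3-en-1-yl)-3-methyloxiran-2-yl)-5-methyl-2-(propan-2-ylidene)octane-1,5-diol (epimer mixture at the new carbinol), via dilithio species 23 (not isolated), via alkenylcerium reagent 24 (not isolated)
Conditions: 11 (1.2 equiv), t-BuLi (3 equiv per 11), THF, –78 °C; anhydrous CeCl3, –78 °C; then 22, –78 °C; aq. NH4Cl
Reagents that add atoms: none
Why: O-deprotonation and Br/Li exchange, transmetalation to the non-basic alkenylcerium (which does not exchange with the vinyl iodide) and 1,2-addition to the aldehyde join the two halves at C4–C5, and the new carbinol may form as either epimer because step 15 oxidises it.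

**Step 15**
Reactants: 25 (5R)-8-((tert-butyldimethylsilyl)oxy)-1-((2S,3S)-3-((E)-4-iodopent-3-en-1-yl)-3-methyloxiran-2-yl)-5-methyl-2-(propan-2-ylidene)octane-1,5-diol
Product: 26 (R)-8-((tert-butyldimethylsilyl)oxy)-5-hydroxy-1-((2R,3S)-3-((E)-4-iodopent-3-en-1-yl)-3-methyloxiran-2-yl)-5-methyl-2-(propan-2-ylidene)octan-1-one
Conditions: Dess–Martin periodinane, NaHCO3, CH2Cl2, 0 °C → rt
Reagents that add atoms: none
Why: Dess–Martin oxidation converts the hindered secondary carbinol into the cross-conjugated epoxy ketone, while the tertiary alcohol cannot be oxidised and the non-enolisable epoxide C–H keeps C6/C7 intact.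

**Step 16**
Reactants: 26 (R)-8-((tert-butyldimethylsilyl)oxy)-5-hydroxy-1-((2R,3S)-3-((E)-4-iodopent-3-en-1-yl)-3-methyloxiran-2-yl)-5-methyl-2-(propan-2-ylidene)octan-1-one
Product: 27 (R)-1-((tert-butyldimethylsilyl)oxy)-8-((2R,3S)-3-((E)-4-iodopent-3-en-1-yl)-3-methyloxiran-2-yl)-4-methyl-8-oxo-7-(propan-2-ylidene)octan-4-yl acetate
Conditions: Ac2O, DMAP, Et3N, CH2Cl2, rt → 35 °C
Reagents that add atoms: acetic anhydride, CC(=O)OC(C)=O
Why: DMAP-catalysed O-acylation of the only free hydroxyl installs the tertiary acetate with retention at C1, because the C–O bond is not broken.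

**Step 17**
Reactants: 27 (R)-1-((tert-butyldimethylsilyl)oxy)-8-((2R,3S)-3-((E)-4-iodopent-3-en-1-yl)-3-methyloxiran-2-yl)-4-methyl-8-oxo-7-(propan-2-ylidene)octan-4-yl acetate
Product: 28 (R)-1-hydroxy-8-((2R,3S)-3-((E)-4-iodopent-3-en-1-yl)-3-methyloxiran-2-yl)-4-methyl-8-oxo-7-(propan-2-ylidene)octan-4-yl acetate
Conditions: HF·pyridine, pyridine, THF, 0 °C → rt
Reagents that add atoms: none
Why: Buffered fluoride cleaves the primary silyl ether and leaves the tertiary acetate, the epoxy ketone and the vinyl iodide untouched.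

**Step 18**
Reactants: 28 (R)-1-hydroxy-8-((2R,3S)-3-((E)-4-iodopent-3-en-1-yl)-3-methyloxiran-2-yl)-4-methyl-8-oxo-7-(propan-2-ylidene)octan-4-yl acetate
Product: 29 (R)-8-((2R,3S)-3-((E)-4-iodopent-3-en-1-yl)-3-methyloxiran-2-yl)-4-methyl-1,8-dioxo-7-(propan-2-ylidene)octan-4-yl acetate
Conditions: Dess–Martin periodinane, NaHCO3, CH2Cl2, 0 °C
Reagents that add atoms: none
Why: Buffered Dess–Martin oxidation takes the primary alcohol to the C12 aldehyde without over-oxidation or loss of the γ-acetate.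

**Step 19**
Reactants: 29 (R)-8-((2R,3S)-3-((E)-4-iodopent-3-en-1-yl)-3-methyloxiran-2-yl)-4-methyl-1,8-dioxo-7-(propan-2-ylidene)octan-4-yl acetate
Product: 31 (1R,6R,7S,10E,12R)-12-hydroxy-1,7,11-trimethyl-5-oxo-4-(propan-2-ylidene)-6,7-epoxycyclotetradec-10-en-1-yl acetate (CNP0404804.1), via alkenylchromium(III) species 30 (not isolated)
Conditions: CrCl2 (10 equiv), NiCl2 (cat.), degassed DMSO/THF, rt, syringe-pump addition to 2 mM; aq. work-up, chromatography
Reagents that add atoms: none
Why: In the Nozaki–Hiyama–Kishi macrocyclisation the Ni-catalysed alkenylchromium forms with retention of the (E) geometry and adds only to the aldehyde (not the ketone or acetate) to close the 14-membered ring, with C12 set by macrocyclic substrate control so that the (12R)-epimer is isolated by chromatography and the first fallback applies if it is not the major one.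

**Compound list**
1 | pent-4-yn-1-ol | C#CCCCO | starting material
2 | tert-butyldimethyl(pent-4-yn-1-yloxy)silane | C#CCCCO[Si](C)(C)C(C)(C)C | intermediate
3 | (E)-[5-((tert-butyldimethylsilyl)oxy)-2-methylpent-1-en-1-yl]dimethylalane (formed in the flask) | C[Al](C)/C=C(\C)CCCO[Si](C)(C)C(C)(C)C | intermediate
4 | (E)-6-((tert-butyldimethylsilyl)oxy)-3-methylhex-2-en-1-ol | OC/C=C(\C)CCCO[Si](C)(C)C(C)(C)C | intermediate
5 | ((2S,3S)-3-(3-((tert-butyldimethylsilyl)oxy)propyl)-3-methyloxiran-2-yl)methanol | OC[C@@H]1O[C@@]1(C)CCCO[Si](C)(C)C(C)(C)C | intermediate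
6 | tert-butyl(3-((2S,3R)-3-(iodomethyl)-2-methyloxiran-2-yl)propoxy)dimethylsilane | IC[C@@H]1O[C@@]1(C)CCCO[Si](C)(C)C(C)(C)C | intermediate
7 | (S)-6-((tert-butyldimethylsilyl)oxy)-3-methylhex-1-en-3-ol | C=C[C@](O)(C)CCCO[Si](C)(C)C(C)(C)C | intermediate
8 | acetone | CC(C)=O | starting material
9 | 1,1-dibromo-2-methylprop-1-ene | CC(C)=C(Br)Br | intermediate
10 | (R)-1-(9-borabicyclo[3.3.1]nonan-9-yl)-6-((tert-butyldimethylsilyl)oxy)-3-methylhexan-3-ol (formed in the flask; same spatial arrangement as 7) | B1(C2CCCC1CCC2)CC[C@](O)(C)CCCO[Si](C)(C)C(C)(C)C | intermediate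
11 | (S)-7-bromo-1-((tert-butyldimethylsilyl)oxy)-4,8-dimethylnon-7-en-4-ol | CC(C)=C(Br)CC[C@](O)(C)CCCO[Si](C)(C)C(C)(C)C | intermediate
12 | trimethyl(prop-1-yn-1-yl)silane | CC#C[Si](C)(C)C | starting material
13 | 1-bromobut-2-yne | CC#CCBr | starting material
14 | (3-(trimethylsilyl)prop-2-yn-1-yl)lithium (formed in the flask) | [Li]CC#C[Si](C)(C)C | intermediate
15 | hepta-1,5-diyn-1-yltrimethylsilane | CC#CCCC#C[Si](C)(C)C | intermediate
16 | hepta-1,5-diyne | CC#CCCC#C | intermediate
17 | (E)-dimethyl(2-methylhept-1-en-5-yn-1-yl)alane (formed in the flask) | C[Al](C)/C=C(\C)CCC#CC | intermediate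
18 | (E)-3-methyloct-2-en-6-yn-1-ol | OC/C=C(\C)CCC#CC | intermediate
19 | chlorozirconocene alkoxide of (2E,6E)-7-(chlorozirconocenyl)-3-methylocta-2,6-dien-1-ol (formed in the flask) | Cl[Zr](OC/C=C(\C)CC/C=C(\C)[Zr](Cl)(C1C=CC=C1)C1C=CC=C1)(C1C=CC=C1)C1C=CC=C1 | intermediate
20 | (2E,6E)-7-iodo-3-methylocta-2,6-dien-1-ol | OC/C=C(\C)CC/C=C(\C)I | intermediate
21 | ((2S,3S)-3-((E)-4-iodopent-3-en-1-yl)-3-methyloxiran-2-yl)methanol | OC[C@@H]1O[C@@]1(C)CC/C=C(\C)I | intermediate
22 | (2R,3S)-3-((E)-4-iodopent-3-en-1-yl)-3-methyloxirane-2-carbaldehyde | O=C[C@@H]1O[C@@]1(C)CC/C=C(\C)I | intermediate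
23 | O,C-dilithio derivative of 11 (lithium alkoxide and alkenyllithium; formed in the flask) | CC(C)=C([Li])CC[C@](O[Li])(C)CCCO[Si](C)(C)C(C)(C)C | intermediate
24 | alkenylcerium dichloride derived from 23 (lithium alkoxide; formed in the flask) | CC(C)=C([Ce](Cl)Cl)CC[C@](O[Li])(C)CCCO[Si](C)(C)C(C)(C)C | intermediate
25 | (5R)-8-((tert-butyldimethylsilyl)oxy)-1-((2S,3S)-3-((E)-4-iodopent-3-en-1-yl)-3-methyloxiran-2-yl)-5-methyl-2-(propan-2-ylidene)octane-1,5-diol (both epimers at C1 of the octane chain) | CC(C)=C(CC[C@](O)(C)CCCO[Si](C)(C)C(C)(C)C)C(O)[C@@H]1O[C@@]1(C)CC/C=C(\C)I | intermediate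
26 | (R)-8-((tert-butyldimethylsilyl)oxy)-5-hydroxy-1-((2R,3S)-3-((E)-4-iodopent-3-en-1-yl)-3-methyloxiran-2-yl)-5-methyl-2-(propan-2-ylidene)octan-1-one | CC(C)=C(CC[C@](O)(C)CCCO[Si](C)(C)C(C)(C)C)C(=O)[C@@H]1O[C@@]1(C)CC/C=C(\C)I | intermediate
27 | (R)-1-((tert-butyldimethylsilyl)oxy)-8-((2R,3S)-3-((E)-4-iodopent-3-en-1-yl)-3-methyloxiran-2-yl)-4-methyl-8-oxo-7-(propan-2-ylidene)octan-4-yl acetate | CC(C)=C(CC[C@](OC(C)=O)(C)CCCO[Si](C)(C)C(C)(C)C)C(=O)[C@@H]1O[C@@]1(C)CC/C=C(\C)I | intermediate
28 | (R)-1-hydroxy-8-((2R,3S)-3-((E)-4-iodopent-3-en-1-yl)-3-methyloxiran-2-yl)-4-methyl-8-oxo-7-(propan-2-ylidene)octan-4-yl acetate | CC(C)=C(CC[C@](OC(C)=O)(C)CCCO)C(=O)[C@@H]1O[C@@]1(C)CC/C=C(\C)I | intermediate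
29 | (R)-8-((2R,3S)-3-((E)-4-iodopent-3-en-1-yl)-3-methyloxiran-2-yl)-4-methyl-1,8-dioxo-7-(propan-2-ylidene)octan-4-yl acetate | CC(C)=C(CC[C@](OC(C)=O)(C)CCC=O)C(=O)[C@@H]1O[C@@]1(C)CC/C=C(\C)I | intermediate
30 | alkenylchromium(III) dichloride derived from 29 (formed in the flask) | CC(C)=C(CC[C@](OC(C)=O)(C)CCC=O)C(=O)[C@@H]1O[C@@]1(C)CC/C=C(\C)[Cr](Cl)Cl | intermediate
31 | (1R,6R,7S,10E,12R)-12-hydroxy-1,7,11-trimethyl-5-oxo-4-(propan-2-ylidene)-6,7-epoxycyclotetradec-10-en-1-yl acetate (CNP0404804.1; ring labels of this answer) | CC(=O)O[C@]1(C)CCC(=C(C)C)C(=O)[C@@H]2O[C@@]2(C)CC/C=C(\C)[C@H](O)CC1 | target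

**Totals**
Total step count: 19.
Longest linear sequence: 12 steps (steps 1, 2, 3, 4, 5, 7, 14, 15, 16, 17, 18, 19; the line 8–13 then 14–19 is equally long).

**Three steps most likely to fail**

Step 19 (macrocyclisation): the C12 configuration rests on substrate control, and Cr(II) may also attack the epoxy ketone if the reaction is prolonged. The fallback sets out from 29 and comes back at 31. The ring closure is run as before and the product is taken on as the mixture of 31 and the (12S)-epimer of the target F1. Both are oxidised together (Dess–Martin periodinane or MnO2, CH2Cl2) to the macrocyclic 5,12-diketone F2. F2 is then reduced with (S)-Me-CBS and catecholborane in toluene at –78 °C. The less hindered C12 enone carbonyl reacts in preference to the C5 ketone, which is flanked by the tetrasubstituted alkene and the oxirane, and the catalyst delivers hydride under reagent control to give the (12R)-alcohol 31.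

Step 7 (mono-coupling of the gem-dibromide): double coupling or slow transmetalation of the hydroxy borane may occur. The fallback sets out from 7 and comes back at 11, replacing the cross-coupling by a polar alkylation. Compound 7 is silylated (TMSCl, imidazole) to the bis-silyl ether F3. F3 is hydroborated with 9-BBN to the borane F4 and oxidised (NaBO3) to the primary alcohol F5. F5 is converted (I2, PPh3, imidazole) into the primary iodide F6. F6 alkylates the carbenoid 1-bromo-1-lithio-2-methylpropene F7 (from 9 and n-BuLi in THF/Et2O/pentane at –110 °C, then HMPA) to give the silylated bromoalkene F8. K2CO3 in MeOH removes the trimethylsilyl group and gives 11.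

Step 14 (fragment union): the epoxy aldehyde may decompose, or addition of the hindered alkenyl metal may be poor. The fallback sets out from 22 and comes back at 26, replacing carbonyl addition plus oxidation by an acyl substitution. Pinnick oxidation of 22 (NaClO2, NaH2PO4, 2-methylbut-2-ene, t-BuOH/H2O) gives the glycidic acid F9. Coupling with MeNHOMe·HCl (EDC, N-methylmorpholine, CH2Cl2) gives the Weinreb amide F10. F10 is acylated by the alkenylcerium reagent 24, made from 11 as in step 14, in THF at –78 °C. The chelated tetrahedral adduct collapses on work-up to ketone 26, so carbinol 25 and step 15 are bypassed.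

**Further compounds**
F1 | step 19 | (1R,6R,7S,10E,12S)-12-hydroxy-1,7,11-trimethyl-5-oxo-4-(propan-2-ylidene)-6,7-epoxycyclotetradec-10-en-1-yl acetate (12-epimer of 31) | CC(=O)O[C@]1(C)CCC(=C(C)C)C(=O)[C@@H]2O[C@@]2(C)CC/C=C(\C)[C@@H](O)CC1
F2 | step 19 | (1R,6R,7S,10E)-1,7,11-trimethyl-5,12-dioxo-4-(propan-2-ylidene)-6,7-epoxycyclotetradec-10-en-1-yl acetate | CC(=O)O[C@]1(C)CCC(=C(C)C)C(=O)[C@@H]2O[C@@]2(C)CC/C=C(\C)C(=O)CC1
F3 | step 7 | (S)-tert-butyldimethyl((4-methyl-4-((trimethylsilyl)oxy)hex-5-en-1-yl)oxy)silane | C=C[C@](O[Si](C)(C)C)(C)CCCO[Si](C)(C)C(C)(C)C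
F4 | step 7 | B-alkyl-9-BBN adduct of F3 (boron on the terminal carbon; formed in the flask) | B1(C2CCCC1CCC2)CC[C@](O[Si](C)(C)C)(C)CCCO[Si](C)(C)C(C)(C)C
F5 | step 7 | (S)-6-((tert-butyldimethylsilyl)oxy)-3-methyl-3-((trimethylsilyl)oxy)hexan-1-ol | OCC[C@](O[Si](C)(C)C)(C)CCCO[Si](C)(C)C(C)(C)C
F6 | step 7 | (S)-tert-butyl((6-iodo-4-methyl-4-((trimethylsilyl)oxy)hexyl)oxy)dimethylsilane | ICC[C@](O[Si](C)(C)C)(C)CCCO[Si](C)(C)C(C)(C)C
F7 | step 7 | 1-bromo-1-lithio-2-methylprop-1-ene (formed in the flask) | CC(C)=C([Li])Br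
F8 | step 7 | (S)-7-bromo-1-((tert-butyldimethylsilyl)oxy)-4,8-dimethyl-4-((trimethylsilyl)oxy)non-7-ene | CC(C)=C(Br)CC[C@](O[Si](C)(C)C)(C)CCCO[Si](C)(C)C(C)(C)C
F9 | step 14 | (2R,3S)-3-((E)-4-iodopent-3-en-1-yl)-3-methyloxirane-2-carboxylic acid | OC(=O)[C@@H]1O[C@@]1(C)CC/C=C(\C)I
F10 | step 14 | (2R,3S)-3-((E)-4-iodopent-3-en-1-yl)-N-methoxy-N,3-dimethyloxirane-2-carboxamide | CON(C)C(=O)[C@@H]1O[C@@]1(C)CC/C=C(\C)I
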